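**Plan**
- Retrosynthetic cuts: the ten O–benzyl bonds; O1–C2 (Mitsunobu closure); C2–ring B (aryl Grignard on a lactol); C3–C4 together with the acyl O1–C2 bond (enolate/ortho-quinone methide annulation); C4–C8' (aryllithium plus ring A aldehyde).
- Forward order: rings D, F and E come intact from (+)-catechin; C8' is joined to the ring A aldehyde carbon (the future C4); ring C closes first as a lactone, is opened at the lactol level by the ring B nucleophile and is closed again at O1–C2; hydrogenolysis ends the route.
- Enabling feature: in the upper flavan (ring C = O1, C2, C3, C4, C4a, C8a) O3 on C3 and the C8' aryl (ring D) on C4 are cis, the relationship an endo [4+2] between a ring A ortho-quinone methide (O1, C8a, C4a, C4) and a Z-enolate (C2, C3) delivers.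
- Stereochemistry: C2' and C3' come from (+)-catechin; C3 and C4 come from catalyst control and endo approach in the annulation; C2 comes from chelation-controlled aryl addition followed by inversion in the Mitsunobu closure.

Key step: step 8

Remark: flavan numbering is used for every intermediate (upper unit unprimed with rings A and B; catechin unit primed with rings D, F and E). "Penta-O-benzylcatechin-8-yl" means (2R,3S)-3,5,7-tris(benzyloxy)-2-[3,4-bis(benzyloxy)phenyl]chroman-8-yl. The epimers at the future C4 in the carbinol and sulfone intermediates are carried together, because this centre becomes trigonal in the quinone methide. Ring B is carried as benzyl ethers, since methyl ethers could not be removed at the end.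

**Route**

Step 1
Reactants: 1 (+)-catechin
Product: 2 5,7,3',4'-tetra-O-benzyl-(+)-catechin
Conditions: BnBr, K2CO3, DMF, rt
Reagents that add atoms: benzyl bromide, BrCc1ccccc1
Why: Williamson etherification of the four phenols, which are far more acidic than the C3 alcohol, with a carbonate base that leaves both stereocentres untouched.

Step 2
Reactants: 2 5,7,3',4'-tetra-O-benzyl-(+)-catechin
Product: 3 8-bromo-5,7,3',4'-tetra-O-benzyl-(+)-catechin
Conditions: NBS, CH2Cl2, −78 °C → rt
Reagents that add atoms: N-bromosuccinimide, O=C1CCC(=O)N1Br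
Why: Electrophilic aromatic bromination of the phloroglucinol-type ring D, where C8 of benzylated flavan-3-ols (C8' of the target) reacts in preference to C6 and to the less activated ring E.

Step 3
Reactants: 3 8-bromo-5,7,3',4'-tetra-O-benzyl-(+)-catechin
Product: 4 8-bromo-3,5,7,3',4'-penta-O-benzyl-(+)-catechin
Conditions: NaH, BnBr, DMF, 0 °C → rt
Reagents that add atoms: benzyl bromide, BrCc1ccccc1
Why: Williamson etherification of the secondary alkoxide removes the last acidic proton before the organolithium step, and the aryl bromide is inert to these conditions.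

Step 4
Reactants: 5 2,4-dihydroxybenzaldehyde
Product: 6 4-(benzyloxy)-2-hydroxybenzaldehyde
Conditions: BnBr, NaHCO3, MeCN, reflux
Reagents that add atoms: benzyl bromide, BrCc1ccccc1
Why: Regioselective Williamson etherification, in which the 2-hydroxyl is held in a hydrogen bond to the aldehyde and is less acidic, so the weak base alkylates only the 4-hydroxyl.

Step 5
Reactants: 6 4-(benzyloxy)-2-hydroxybenzaldehyde
Product: 7 4-(benzyloxy)-2-(tert-butyldimethylsilyloxy)benzaldehyde
Conditions: TBSCl, imidazole, DMF, rt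
Reagents that add atoms: tert-butyldimethylsilyl chloride, CC(C)(C)[Si](C)(C)Cl
Why: Imidazole-promoted silylation masks the remaining phenol so that the aldehyde offers no acidic proton to the aryllithium.

Step 6
Reactants: 4 8-bromo-3,5,7,3',4'-penta-O-benzyl-(+)-catechin; 7 4-(benzyloxy)-2-(tert-butyldimethylsilyloxy)benzaldehyde
Product: 10 5-(benzyloxy)-2-[hydroxy(penta-O-benzylcatechin-8-yl)methyl]phenol (both carbinol epimers), via 8-lithio-penta-O-benzylcatechin 8 (not isolated), via silyl ether carbinol 9 (not isolated)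
Conditions: n-BuLi, THF, −78 °C; then 7, −78 °C; then AcOH, Bu4NF, 0 °C
Reagents that add atoms: none
Why: Bromine–lithium exchange and 1,2-addition of the aryllithium to the aldehyde form C4–C8', and buffered fluoride then cleaves the aryl silyl ether (a silyl shift to the new alkoxide would lead to the same diol), the carbinol centre being left as a mixture because it is erased later.

Step 7
Reactants: 10 5-(benzyloxy)-2-[hydroxy(penta-O-benzylcatechin-8-yl)methyl]phenol
Product: 11 5-(benzyloxy)-2-[(penta-O-benzylcatechin-8-yl)(p-tolylsulfonyl)methyl]phenol (both epimers)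
Conditions: p-TolSO2H, CH2Cl2, 0 °C → rt
Reagents that add atoms: p-toluenesulfinic acid, Cc1ccc(cc1)S(=O)O
Why: SN1 substitution in which the carbinol flanked by two electron-rich aryl rings ionises under the sulfinic acid itself and the cation is captured at sulfur, the standard entry to 2-(sulfonylmethyl)phenols used as quinone methide precursors.

Step 8
Reactants: 11 5-(benzyloxy)-2-[(penta-O-benzylcatechin-8-yl)(p-tolylsulfonyl)methyl]phenol; 12 benzyloxyacetic acid
Product: 15 (3S,4R)-3,7-bis(benzyloxy)-4-(penta-O-benzylcatechin-8-yl)chroman-2-one (cis lactone), via benzyloxyacetic pivalic anhydride 13 (not isolated), via ortho-quinone methide 14 (not isolated)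
Conditions: 12, t-BuCOCl, i-Pr2NEt, CH2Cl2, 0 °C; then 11, (2S,3R)-HyperBTM (10 mol %), i-Pr2NEt, CH2Cl2, −40 °C → rt
Reagents that add atoms: none
Why: The amine removes the ring A phenol proton of 11 and p-toluenesulfinate leaves, giving the E-configured quinone methide 14 (ring D aryl turned away from the carbonyl), while the isothiourea is acylated by anhydride 13 and deprotonated to the Z ammonium enolate held planar by its O···S contact; C3 of the enolate then adds to C4, and the ring A phenoxide closes ring C by 6-exo-trig attack on the acyl-isothiouronium carbon (O1–C2) and releases the catalyst. The closest known reaction type is the isothiourea-catalysed formal [4+2] of carboxylic-acid-derived ammonium enolates with ortho-quinone methides released from 2-(sulfonylalkyl)phenols, which gives cis-3,4-dihydrocoumarins, and the easy amine-base enolisation of benzyloxyacetyl electrophiles is familiar from Staudinger ketene chemistry. C3 is set by the catalyst, whose phenyl group should cover one face of the enolate so that C4 bonds to the open face and C3 becomes S (if the sense proved opposite, the enantiomeric catalyst would be used). C4 is set by the endo-type approach, with the benzyloxy group under ring A and the bulky catalyst pointing outward, so that the benzyloxy group and the outward ring D aryl end up cis (C4 R). The step needs the cis C3/C4 pair in one absolute sense although the catechin centres are remote; this rests on catalyst control, on the E geometry enforced by the two ortho substituents of ring D, and on the benzylation of every ring D and ring E phenol, which leaves ring A as the only site that can form a quinone methide. The amine base is expected to be too weak to enolise the product lactone at C3 at a useful rate.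

Step 9
Reactants: 15 (3S,4R)-3,7-bis(benzyloxy)-4-(penta-O-benzylcatechin-8-yl)chroman-2-one
Product: 16 (3S,4R)-3,7-bis(benzyloxy)-4-(penta-O-benzylcatechin-8-yl)chroman-2-ol (both anomers)
Conditions: i-Bu2AlH, CH2Cl2, −78 °C
Reagents that add atoms: none
Why: Partial reduction of the aryl lactone to the lactol by one hydride at low temperature, as is routine for 4-aryl-dihydrocoumarins, with C3 and C4 untouched.

Step 10
Reactants: 17 5-bromo-1,2,3-trimethoxybenzene
Product: 18 5-bromobenzene-1,2,3-triol
Conditions: BBr3, CH2Cl2, −78 °C → rt; then H2O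
Reagents that add atoms: none
Why: Lewis-acid cleavage of the three aryl methyl ethers (BBr3 demethylation) at the stage of a simple arene, where no sensitive function is present.

Step 11
Reactants: 18 5-bromobenzene-1,2,3-triol
Product: 19 1,2,3-tris(benzyloxy)-5-bromobenzene
Conditions: BnBr, K2CO3, DMF, 60 °C, argon
Reagents that add atoms: benzyl bromide, BrCc1ccccc1
Why: Threefold Williamson etherification under inert gas gives the ring B precursor with hydrogenolysable protecting groups.

Step 12
Reactants: 19 1,2,3-tris(benzyloxy)-5-bromobenzene; 16 (3S,4R)-3,7-bis(benzyloxy)-4-(penta-O-benzylcatechin-8-yl)chroman-2-ol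
Product: 21 (1S,2S,3R)-2-(benzyloxy)-3-[4-(benzyloxy)-2-hydroxyphenyl]-3-(penta-O-benzylcatechin-8-yl)-1-[3,4,5-tris(benzyloxy)phenyl]propan-1-ol (flavan C2 S, C3 S, C4 R), via 3,4,5-tris(benzyloxy)phenylmagnesium bromide 20 (not isolated)
Conditions: 19, Mg, THF, 40 °C; then 16, THF–CH2Cl2, −78 → 0 °C; aq. NH4Cl
Reagents that add atoms: none
Why: Grignard addition to a lactol, in which the first equivalent deprotonates 16 and opens it to the phenoxide aldehyde and the second adds to C2 under Cram chelate control (magnesium bridging the aldehyde oxygen and the C3 benzyloxy group, attack on the face away from the large C4 substituent), which should give the 2,3-syn alcohol with C2 S.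

Step 13
Reactants: 21 (1S,2S,3R)-2-(benzyloxy)-3-[4-(benzyloxy)-2-hydroxyphenyl]-3-(penta-O-benzylcatechin-8-yl)-1-[3,4,5-tris(benzyloxy)phenyl]propan-1-ol
Product: 22 deca-O-benzyl-robinetinidol-(4β→8)-catechin, (2R,3S,4R)-3,7-bis(benzyloxy)-4-(penta-O-benzylcatechin-8-yl)-2-[3,4,5-tris(benzyloxy)phenyl]chroman
Conditions: PPh3, DIAD, THF, 0 °C → rt
Reagents that add atoms: none
Why: Intramolecular Mitsunobu etherification, in which the ring A phenol is the acidic partner and the oxyphosphonium salt of the C2 alcohol is displaced by O1 in a 6-exo-tet closure with inversion, turning C2 S into C2 R and placing ring B trans to O3.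

Step 14
Reactants: 22 deca-O-benzyl-robinetinidol-(4β→8)-catechin
Product: 23 robinetinidol-(4β→8)-catechin (CNP0261864.3), upper unit 2R,3S,4R and lower unit 2'R,3'S
Conditions: H2 (1 atm), Pd(OH)2/C, THF–MeOH, rt
Reagents that add atoms: none
Why: Hydrogenolysis of all ten benzyl ethers under neutral conditions, which is standard for benzylated oligoflavanoids and leaves the C4–C8' bond and the flavan C–O bonds intact.

**Compound list**

1 | (+)-catechin, (2R,3S) | O[C@H]1Cc2c(O)cc(O)cc2O[C@@H]1c1ccc(O)c(O)c1 | starting material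
2 | 5,7,3',4'-tetra-O-benzyl-(+)-catechin | O[C@H]1Cc2c(OCc3ccccc3)cc(OCc3ccccc3)cc2O[C@@H]1c1ccc(OCc2ccccc2)c(OCc2ccccc2)c1 | intermediate
3 | 8-bromo-5,7,3',4'-tetra-O-benzyl-(+)-catechin | O[C@H]1Cc2c(OCc3ccccc3)cc(OCc3ccccc3)c(Br)c2O[C@@H]1c1ccc(OCc2ccccc2)c(OCc2ccccc2)c1 | intermediate
4 | 8-bromo-3,5,7,3',4'-penta-O-benzyl-(+)-catechin | Brc1c(OCc2ccccc2)cc(OCc2ccccc2)c2c1O[C@H](c1ccc(OCc3ccccc3)c(OCc3ccccc3)c1)[C@@H](OCc1ccccc1)C2 | intermediate
5 | 2,4-dihydroxybenzaldehyde | O=Cc1ccc(O)cc1O | starting material
6 | 4-(benzyloxy)-2-hydroxybenzaldehyde | O=Cc1ccc(OCc2ccccc2)cc1O | intermediate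
7 | 4-(benzyloxy)-2-(tert-butyldimethylsilyloxy)benzaldehyde | O=Cc1ccc(OCc2ccccc2)cc1O[Si](C)(C)C(C)(C)C | intermediate
8 | 8-lithio-penta-O-benzylcatechin (formed in the flask) | [Li]c1c(OCc2ccccc2)cc(OCc2ccccc2)c2c1O[C@H](c1ccc(OCc3ccccc3)c(OCc3ccccc3)c1)[C@@H](OCc1ccccc1)C2 | intermediate
9 | [4-(benzyloxy)-2-(tert-butyldimethylsilyloxy)phenyl](penta-O-benzylcatechin-8-yl)methanol, both epimers (formed in the flask) | OC(c1ccc(OCc2ccccc2)cc1O[Si](C)(C)C(C)(C)C)c1c(OCc2ccccc2)cc(OCc2ccccc2)c2c1O[C@H](c1ccc(OCc3ccccc3)c(OCc3ccccc3)c1)[C@@H](OCc1ccccc1)C2 | intermediate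
10 | 5-(benzyloxy)-2-[hydroxy(penta-O-benzylcatechin-8-yl)methyl]phenol, both epimers | OC(c1ccc(OCc2ccccc2)cc1O)c1c(OCc2ccccc2)cc(OCc2ccccc2)c2c1O[C@H](c1ccc(OCc3ccccc3)c(OCc3ccccc3)c1)[C@@H](OCc1ccccc1)C2 | intermediate
11 | 5-(benzyloxy)-2-[(penta-O-benzylcatechin-8-yl)(p-tolylsulfonyl)methyl]phenol, both epimers | Cc1ccc(cc1)S(=O)(=O)C(c1ccc(OCc2ccccc2)cc1O)c1c(OCc2ccccc2)cc(OCc2ccccc2)c2c1O[C@H](c1ccc(OCc3ccccc3)c(OCc3ccccc3)c1)[C@@H](OCc1ccccc1)C2 | intermediate
12 | benzyloxyacetic acid | OC(=O)COCc1ccccc1 | starting material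
13 | benzyloxyacetic pivalic anhydride (formed in the flask) | CC(C)(C)C(=O)OC(=O)COCc1ccccc1 | intermediate
14 | (E)-3-(benzyloxy)-6-[(penta-O-benzylcatechin-8-yl)methylidene]cyclohexa-2,4-dien-1-one, ring A ortho-quinone methide (formed in the flask) | O=C1C=C(OCc2ccccc2)C=C/C1=C\c1c(OCc2ccccc2)cc(OCc2ccccc2)c2c1O[C@H](c1ccc(OCc3ccccc3)c(OCc3ccccc3)c1)[C@@H](OCc1ccccc1)C2 | intermediate
15 | (3S,4R)-3,7-bis(benzyloxy)-4-(penta-O-benzylcatechin-8-yl)chroman-2-one | c1ccccc1COc1ccc2c(c1)OC(=O)[C@@H](OCc1ccccc1)[C@H]2c1c(OCc2ccccc2)cc(OCc2ccccc2)c2c1O[C@H](c1ccc(OCc3ccccc3)c(OCc3ccccc3)c1)[C@@H](OCc1ccccc1)C2 | intermediate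
16 | (3S,4R)-3,7-bis(benzyloxy)-4-(penta-O-benzylcatechin-8-yl)chroman-2-ol, both anomers | c1ccccc1COc1ccc2c(c1)OC(O)[C@@H](OCc1ccccc1)[C@H]2c1c(OCc2ccccc2)cc(OCc2ccccc2)c2c1O[C@H](c1ccc(OCc3ccccc3)c(OCc3ccccc3)c1)[C@@H](OCc1ccccc1)C2 | intermediate
17 | 5-bromo-1,2,3-trimethoxybenzene | COc1cc(Br)cc(OC)c1OC | starting material
18 | 5-bromobenzene-1,2,3-triol | Oc1cc(Br)cc(O)c1O | intermediate
19 | 1,2,3-tris(benzyloxy)-5-bromobenzene | Brc1cc(OCc2ccccc2)c(OCc2ccccc2)c(OCc2ccccc2)c1 | intermediate
20 | 3,4,5-tris(benzyloxy)phenylmagnesium bromide (formed in the flask) | Br[Mg]c1cc(OCc2ccccc2)c(OCc2ccccc2)c(OCc2ccccc2)c1 | intermediate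
21 | (1S,2S,3R)-2-(benzyloxy)-3-[4-(benzyloxy)-2-hydroxyphenyl]-3-(penta-O-benzylcatechin-8-yl)-1-[3,4,5-tris(benzyloxy)phenyl]propan-1-ol | c1ccccc1COc1ccc(c(O)c1)[C@H](c1c(OCc2ccccc2)cc(OCc2ccccc2)c2c1O[C@H](c1ccc(OCc3ccccc3)c(OCc3ccccc3)c1)[C@@H](OCc1ccccc1)C2)[C@H](OCc1ccccc1)[C@@H](O)c1cc(OCc2ccccc2)c(OCc2ccccc2)c(OCc2ccccc2)c1 | intermediate
22 | deca-O-benzyl-robinetinidol-(4β→8)-catechin | c1ccccc1COc1ccc2c(c1)O[C@H](c1cc(OCc3ccccc3)c(OCc3ccccc3)c(OCc3ccccc3)c1)[C@@H](OCc1ccccc1)[C@H]2c1c(OCc2ccccc2)cc(OCc2ccccc2)c2c1O[C@H](c1ccc(OCc3ccccc3)c(OCc3ccccc3)c1)[C@@H](OCc1ccccc1)C2 | intermediate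
23 | robinetinidol-(4β→8)-catechin (CNP0261864.3) | Oc1ccc2c(c1)O[C@H](c1cc(O)c(O)c(O)c1)[C@@H](O)[C@H]2c1c(O)cc(O)c2c1O[C@H](c1ccc(O)c(O)c1)[C@@H](O)C2 | target

**Step count and risks**

Total step count: 14. Longest linear sequence: 10 steps (from (+)-catechin: steps 1, 2, 3, 6, 7, 8, 9, 12, 13, 14).

Steps most likely to fail:

Step 8. The enolate may add too slowly to the sterically shielded, donor-stabilised quinone methide, the face selectivity may be poor, or C3 may epimerise under the amine base. The fallback sets out from 11 and comes back at 15, and replaces catalyst control by a stoichiometric auxiliary. (R)-4-Benzyloxazolidin-2-one would be N-acylated with benzyloxyacetyl chloride (n-BuLi, THF, −78 °C) to give (R)-4-benzyl-3-[(benzyloxy)acetyl]oxazolidin-2-one F1. Its chelated Z sodium enolate (NaN(SiMe3)2, THF, −78 °C) would be combined with the quinone methide released from 11 by a second equivalent of NaN(SiMe3)2. Conjugate addition on the enolate face remote from the auxiliary benzyl group should give the phenol imide (2S,3R)-2-(benzyloxy)-3-[4-(benzyloxy)-2-hydroxyphenyl]-3-(penta-O-benzylcatechin-8-yl)propanoyl oxazolidinone F2 with C3 S. On warming, its phenoxide should displace the oxazolidinone (6-exo-trig acyl transfer) and return lactone 15. A C4 epimer would be a diastereomer and would be removed by chromatography.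

Step 12. Chelation control may be insufficient (wrong C2 epimer), the magnesium lactolate may open sluggishly, or the transient aldehyde may enolise at C3. The fallback sets out from 15 and comes back at 21; it works at the ketone oxidation level and omits step 9. 3,4,5-Tris(benzyloxy)phenyllithium F3 (from 19 and n-BuLi, THF, −78 °C) would be added to lactone 15 at −78 °C. Collapse of the adduct with loss of the ring A phenoxide should give the keto phenol (2S,3R)-2-(benzyloxy)-3-[4-(benzyloxy)-2-hydroxyphenyl]-3-(penta-O-benzylcatechin-8-yl)-1-[3,4,5-tris(benzyloxy)phenyl]propan-1-one F4. Reduction with the non-chelating K[HB(s-Bu)3] in THF at −78 °C should follow the polar Felkin–Anh model (hydride anti to the C3 benzyloxy group) and give the same syn alcohol 21.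

Step 13. The activated, electron-rich C2 alcohol may ionise before displacement, with loss of stereospecificity, or the hindered SN2 closure may fail. The fallback sets out from 21 and comes back at 22, and replaces the stereospecific displacement by an acid-catalysed cyclodehydration under thermodynamic control. Catalytic camphorsulfonic acid (or BF3·OEt2) in CH2Cl2 should ionise C2–OH to the benzylic cation stabilised by the para-benzyloxy group of ring B. The ring A phenol then closes O1–C2 through the chair-like arrangement with ring B equatorial, so 2,3-trans 22 is expected whatever the C2 configuration of 21. The anti epimer from an unselective step 12 would converge as well, and the 5-deoxy ring A should make the C4–C8' bond tolerant of mild acid. No new compound is made on this path (F0).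

Further compounds
F1 | step 8 | (R)-4-benzyl-3-[(benzyloxy)acetyl]oxazolidin-2-one | O=C1N(C(=O)COCc2ccccc2)[C@H](Cc2ccccc2)CO1
F2 | step 8 | (R)-4-benzyl-3-[(2S,3R)-2-(benzyloxy)-3-[4-(benzyloxy)-2-hydroxyphenyl]-3-(penta-O-benzylcatechin-8-yl)propanoyl]oxazolidin-2-one | c1ccccc1COc1ccc(c(O)c1)[C@H](c1c(OCc2ccccc2)cc(OCc2ccccc2)c2c1O[C@H](c1ccc(OCc3ccccc3)c(OCc3ccccc3)c1)[C@@H](OCc1ccccc1)C2)[C@H](OCc1ccccc1)C(=O)N1C(=O)OC[C@H]1Cc1ccccc1
F3 | step 12 | 3,4,5-tris(benzyloxy)phenyllithium | [Li]c1cc(OCc2ccccc2)c(OCc2ccccc2)c(OCc2ccccc2)c1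
F4 | step 12 | (2S,3R)-2-(benzyloxy)-3-[4-(benzyloxy)-2-hydroxyphenyl]-3-(penta-O-benzylcatechin-8-yl)-1-[3,4,5-tris(benzyloxy)phenyl]propan-1-one | c1ccccc1COc1ccc(c(O)c1)[C@H](c1c(OCc2ccccc2)cc(OCc2ccccc2)c2c1O[C@H](c1ccc(OCc3ccccc3)c(OCc3ccccc3)c1)[C@@H](OCc1ccccc1)C2)[C@H](OCc1ccccc1)C(=O)c1cc(OCc2ccccc2)c(OCc2ccccc2)c(OCc2ccccc2)c1
F0 | step 13 | none | none
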